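With the ring numbered C1 (gem-dimethyl carbon), C3 (acyloxy carbon), C5 and C6 (oxirane carbons) and C7–C9 (enone chain), the carbon–carbon edge of the oxirane, C5–C6, is at the same time a bond of the cyclohexane, so cutting C5–C6 and C6–O opens both rings to an acyclic methyl ketone that carries an α-chloro ester. One intramolecular Darzens condensation joins the C6 ester enolate to the C5 ketone and lets the C5 alkoxide expel chloride from C6, closing cyclohexane and oxirane and setting C5 and C6 from the C3 stereocentre. The precursor, ethyl (5S)-2-chloro-3,3-dimethyl-7-oxo-5-silyloxyoctanoate, comes from 3,3-dimethylglutaric anhydride by asymmetric methallylboration; reduction, olefination, desilylation and myristoylation follow.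

Key step: step 7

Remark: compounds 11 to 13 are carried as mixtures of epimers at the chlorine-bearing carbon, because that centre becomes a planar enolate carbon in step 7.

Step 1
Reactants: 1 3,3-dimethylglutaric anhydride
Product: 2 5-ethoxy-3,3-dimethyl-5-oxopentanoic acid (monoethyl 3,3-dimethylglutarate)
Conditions: EtOH, reflux
Reagents that add atoms: ethanol, CCO
Why: Alcoholysis of a cyclic anhydride (nucleophilic acyl substitution); the anhydride is symmetrical, so only one half ester can form, and the carboxylic acid set free does not esterify without acid catalysis.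

Step 2
Reactants: 2 5-ethoxy-3,3-dimethyl-5-oxopentanoic acid
Product: 4 ethyl 3,3-dimethyl-5-oxopentanoate, via acid chloride 3 (not isolated)
Conditions: (COCl)2, cat. DMF, CH2Cl2, 0 °C → rt; evaporate; H2 (1 atm), Pd/BaSO4, 2,6-lutidine, THF, rt
Reagents that add atoms: none
Why: Acid chloride formation followed by Rosenmund reduction; the lutidine-moderated Pd/BaSO4 hydrogenolyses the C–Cl bond and should stop at the aldehyde, the ethyl ester is inert to both operations, and no lactone-prone hydroxy ester is passed through.

Step 3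
Reactants: 4 ethyl 3,3-dimethyl-5-oxopentanoate; 5 3-chloro-2-methylpropene
Product: 8 ethyl (5R)-5-hydroxy-3,3,7-trimethyloct-7-enoate, via 2-methylallylmagnesium chloride 6 (not isolated), via B-(2-methylallyl)diisopinocampheylborane 7 (not isolated)
Conditions: 5, Mg, THF, 0 °C → rt; (+)-Ipc2BOMe [the enantiomer made from (−)-α-pinene], Et2O, −78 °C → rt; 4, −78 °C; NaH2PO4/Na2HPO4 buffer (pH 7), MeOH, 30% H2O2, 0 °C → rt
Reagents that add atoms: none
Why: Brown asymmetric allylboration with the 2-methylallyl reagent: the aldehyde binds boron and the allyl group is delivered through a six-membered chair transition state in which the isopinocampheyl groups of (−)-α-pinene origin leave the Re face of the aldehyde open, which should give the (5R) carbinol (the C3 configuration of the target), while the borane ignores the ester and the neutral oxidative work-up frees the δ-hydroxy ester without lactonising it.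

Step 4
Reactants: 8 ethyl (5R)-5-hydroxy-3,3,7-trimethyloct-7-enoate
Product: 9 ethyl (5R)-5-(tert-butyldimethylsilyloxy)-3,3,7-trimethyloct-7-enoate
Conditions: TBSOTf, 2,6-lutidine, CH2Cl2, −78 → 0 °C
Reagents that add atoms: tert-butyldimethylsilyl trifluoromethanesulfonate, CC(C)(C)[Si](C)(C)OS(=O)(=O)C(F)(F)F
Why: O-silylation of a secondary alcohol by a silyl triflate with a hindered pyridine base, fast enough at low temperature to outrun δ-lactonisation and leaving the stereocentre untouched.

Step 5
Reactants: 9 ethyl (5R)-5-(tert-butyldimethylsilyloxy)-3,3,7-trimethyloct-7-enoate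
Product: 11 ethyl (5R)-5-(tert-butyldimethylsilyloxy)-2-chloro-3,3,7-trimethyloct-7-enoate as a mixture of C2 epimers, via lithium ester enolate 10 (not isolated)
Conditions: LiN(iPr)2, THF, −78 °C; cannulated into C2Cl6, THF, −78 → −40 °C
Reagents that add atoms: hexachloroethane, ClC(Cl)(Cl)C(Cl)(Cl)Cl
Why: Electrophilic α-chlorination of a lithium ester enolate by positive-chlorine transfer from C2Cl6; the C2 methylene is the only acidic site, and inverse addition together with the neopentyl environment should suppress the proton exchange that leads to dichlorination.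

Step 6
Reactants: 11 ethyl (5R)-5-(tert-butyldimethylsilyloxy)-2-chloro-3,3,7-trimethyloct-7-enoate
Product: 13 ethyl (5S)-5-(tert-butyldimethylsilyloxy)-2-chloro-3,3-dimethyl-7-oxooctanoate as a mixture of C2 epimers, via secondary ozonide 12 (not isolated)
Conditions: O3, CH2Cl2, −78 °C; PPh3, −78 °C → rt
Reagents that add atoms: ozone, [O-][O+]=O
Why: Ozonolysis (Criegee mechanism) of the 1,1-disubstituted alkene with reductive work-up unveils the methyl ketone, the silyl ether and the hindered α-chloro ester being inert to ozone and to PPh3 (the descriptor at C5 changes from R to S only because the ligand priorities change).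

Step 7
Reactants: 13 ethyl (5S)-5-(tert-butyldimethylsilyloxy)-2-chloro-3,3-dimethyl-7-oxooctanoate
Product: 15 ethyl (1S,4S,6R)-4-(tert-butyldimethylsilyloxy)-2,2,6-trimethyl-7-oxabicyclo[4.1.0]heptane-1-carboxylate, via potassium chlorohydrin alkoxide 14 (not isolated)
Conditions: KOtBu, THF, −78 → −30 °C
Reagents that add atoms: none
Why: KOtBu reversibly removes the hydrogen on the chlorine-bearing carbon, the most acidic C–H of 13, and the ester enolate adds to the methyl ketone (6-(enolexo)-exo-trig aldol addition, which closes the cyclohexane through C5–C6) to give aldolate 14, whose alkoxide displaces the neighbouring chloride from the rear (3-exo-tet, which closes the oxirane through C6–O). The closest known reaction type is the Darzens glycidic ester condensation of an α-chloro ester with a ketone, run here within one molecule. C5 and C6 are set together by the ring-closing chair: only an aldolate with O− and Cl trans-diaxial can close, and of the two such chairs only the one that keeps the C3 silyloxy group equatorial escapes a syn-diaxial clash with the axial C1 methyl group and the axial C5 oxygen, so the oxirane oxygen should end up trans to the C3 oxygen, the (3S,5R,6S) array of the target. Aldolates that cannot close return by retro-aldol and are funnelled through the productive one, and the two C2 epimers of 13 converge in the planar enolate. The selectivity that the step needs is chemoselectivity over enolisation of the ketone followed by β-loss of silanolate, and it is secured by the greater acidity of the α-chloro ester C–H, by the fast ring-forming aldol addition that keeps the ketone masked as aldolate, and by working at or below −30 °C. Product 15 has no α-hydrogen and cannot epimerise or condense further under the base.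

Step 8
Reactants: 15 ethyl (1S,4S,6R)-4-(tert-butyldimethylsilyloxy)-2,2,6-trimethyl-7-oxabicyclo[4.1.0]heptane-1-carboxylate
Product: 16 [(1R,4S,6R)-4-(tert-butyldimethylsilyloxy)-2,2,6-trimethyl-7-oxabicyclo[4.1.0]heptan-1-yl]methanol
Conditions: iBu2AlH, CH2Cl2, −78 → 0 °C; aq. KNaC4H4O6 (potassium sodium tartrate)
Reagents that add atoms: none
Why: Hydride reduction of the ester all the way to the primary alcohol, which avoids a capricious partial reduction; the tetrasubstituted oxirane is too hindered for hydride opening and the silyl ether is inert (the descriptor at the carbinol-bearing oxirane carbon changes only through ligand priorities).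

Step 9
Reactants: 16 [(1R,4S,6R)-4-(tert-butyldimethylsilyloxy)-2,2,6-trimethyl-7-oxabicyclo[4.1.0]heptan-1-yl]methanol; 17 dimethyl (2-oxopropyl)phosphonate
Product: 19 (3E)-4-[(1S,4S,6R)-4-(tert-butyldimethylsilyloxy)-2,2,6-trimethyl-7-oxabicyclo[4.1.0]heptan-1-yl]but-3-en-2-one, via epoxy aldehyde 18 (not isolated)
Conditions: Dess–Martin periodinane, pyridine, CH2Cl2, 0 °C → rt; work-up; 17, NaH, THF, 0 °C → rt
Reagents that add atoms: none
Why: Dess–Martin oxidation followed by Horner–Wadsworth–Emmons olefination; aldehyde 18 has no α-hydrogen and cannot enolise, and the stabilised β-keto phosphonate anion, more nucleophilic than the corresponding phosphorane, should give the E-enone through reversible addition and collapse of the more stable trans-oxaphosphetane.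

Step 10
Reactants: 19 (3E)-4-[(1S,4S,6R)-4-(tert-butyldimethylsilyloxy)-2,2,6-trimethyl-7-oxabicyclo[4.1.0]heptan-1-yl]but-3-en-2-one
Product: 20 (3E)-4-[(1S,4S,6R)-4-hydroxy-2,2,6-trimethyl-7-oxabicyclo[4.1.0]heptan-1-yl]but-3-en-2-one
Conditions: Bu4NF, AcOH, THF, rt
Reagents that add atoms: none
Why: Fluoride-driven cleavage of the Si–O bond; the acetic acid buffer keeps the medium near neutral, so the epoxy enone meets neither alkoxide base nor an acid strong enough to open the oxirane.

Step 11
Reactants: 20 (3E)-4-[(1S,4S,6R)-4-hydroxy-2,2,6-trimethyl-7-oxabicyclo[4.1.0]heptan-1-yl]but-3-en-2-one; 21 tetradecanoyl chloride (myristoyl chloride)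
Product: 22 (1R,3S,6S)-1,5,5-trimethyl-6-[(1E)-3-oxobut-1-en-1-yl]-7-oxabicyclo[4.1.0]heptan-3-yl tetradecanoate (target)
Conditions: pyridine, cat. DMAP, CH2Cl2, 0 °C → rt
Reagents that add atoms: none
Why: Acylation of the secondary equatorial alcohol by an acid chloride under nucleophilic catalysis; it is the only nucleophilic group, and C3 keeps its configuration because its C–O bond is not broken.

Compound list
1 | 3,3-dimethylglutaric anhydride | CC1(C)CC(=O)OC(=O)C1 | starting material
2 | 5-ethoxy-3,3-dimethyl-5-oxopentanoic acid | CCOC(=O)CC(C)(C)CC(=O)O | intermediate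
3 | ethyl 5-chloro-3,3-dimethyl-5-oxopentanoate (acid chloride) | CCOC(=O)CC(C)(C)CC(=O)Cl | intermediate
4 | ethyl 3,3-dimethyl-5-oxopentanoate | CCOC(=O)CC(C)(C)CC=O | intermediate
5 | 3-chloro-2-methylpropene | CC(=C)CCl | starting material
6 | 2-methylallylmagnesium chloride | CC(=C)C[Mg]Cl | intermediate
7 | B-(2-methylallyl)diisopinocampheylborane, isopinocampheyl groups from (−)-α-pinene | CC(=C)CB([C@H]1C[C@H]2C[C@@H]([C@@H]1C)C2(C)C)[C@H]1C[C@H]2C[C@@H]([C@@H]1C)C2(C)C | intermediate
8 | ethyl (5R)-5-hydroxy-3,3,7-trimethyloct-7-enoate | CCOC(=O)CC(C)(C)C[C@H](O)CC(C)=C | intermediate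
9 | ethyl (5R)-5-(tert-butyldimethylsilyloxy)-3,3,7-trimethyloct-7-enoate | CCOC(=O)CC(C)(C)C[C@H](O[Si](C)(C)C(C)(C)C)CC(C)=C | intermediate
10 | lithium (5R)-5-(tert-butyldimethylsilyloxy)-1-ethoxy-3,3,7-trimethylocta-1,7-dien-1-olate (ester enolate) | CCOC([O-])=CC(C)(C)C[C@H](O[Si](C)(C)C(C)(C)C)CC(C)=C.[Li+] | intermediate
11 | ethyl (5R)-5-(tert-butyldimethylsilyloxy)-2-chloro-3,3,7-trimethyloct-7-enoate, both C2 epimers | CCOC(=O)C(Cl)C(C)(C)C[C@H](O[Si](C)(C)C(C)(C)C)CC(C)=C | intermediate
12 | ethyl (5S)-5-(tert-butyldimethylsilyloxy)-2-chloro-3,3-dimethyl-6-(3-methyl-1,2,4-trioxolan-3-yl)hexanoate (secondary ozonide) | CCOC(=O)C(Cl)C(C)(C)C[C@H](O[Si](C)(C)C(C)(C)C)CC1(C)OCOO1 | intermediate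
13 | ethyl (5S)-5-(tert-butyldimethylsilyloxy)-2-chloro-3,3-dimethyl-7-oxooctanoate, both C2 epimers | CCOC(=O)C(Cl)C(C)(C)C[C@H](O[Si](C)(C)C(C)(C)C)CC(C)=O | intermediate
14 | potassium salt of ethyl (1R,2R,4S)-4-(tert-butyldimethylsilyloxy)-1-chloro-2-hydroxy-2,6,6-trimethylcyclohexane-1-carboxylate (O− and Cl trans-diaxial, silyloxy equatorial) | CC(C)(C)[Si](C)(C)O[C@H]1CC(C)(C)[C@](Cl)(C(=O)OCC)[C@@]([O-])(C)C1.[K+] | intermediate
15 | ethyl (1S,4S,6R)-4-(tert-butyldimethylsilyloxy)-2,2,6-trimethyl-7-oxabicyclo[4.1.0]heptane-1-carboxylate (oxirane trans to the silyloxy group) | CC(C)(C)[Si](C)(C)O[C@H]1CC(C)(C)[C@]2(C(=O)OCC)O[C@]2(C)C1 | intermediate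
16 | [(1R,4S,6R)-4-(tert-butyldimethylsilyloxy)-2,2,6-trimethyl-7-oxabicyclo[4.1.0]heptan-1-yl]methanol | CC(C)(C)[Si](C)(C)O[C@H]1CC(C)(C)[C@]2(CO)O[C@]2(C)C1 | intermediate
17 | dimethyl (2-oxopropyl)phosphonate | COP(=O)(CC(C)=O)OC | starting material
18 | (1S,4S,6R)-4-(tert-butyldimethylsilyloxy)-2,2,6-trimethyl-7-oxabicyclo[4.1.0]heptane-1-carbaldehyde | CC(C)(C)[Si](C)(C)O[C@H]1CC(C)(C)[C@]2(C=O)O[C@]2(C)C1 | intermediate
19 | (3E)-4-[(1S,4S,6R)-4-(tert-butyldimethylsilyloxy)-2,2,6-trimethyl-7-oxabicyclo[4.1.0]heptan-1-yl]but-3-en-2-one | CC(C)(C)[Si](C)(C)O[C@H]1CC(C)(C)[C@]2(/C=C/C(C)=O)O[C@]2(C)C1 | intermediate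
20 | (3E)-4-[(1S,4S,6R)-4-hydroxy-2,2,6-trimethyl-7-oxabicyclo[4.1.0]heptan-1-yl]but-3-en-2-one | O[C@H]1CC(C)(C)[C@]2(/C=C/C(C)=O)O[C@]2(C)C1 | intermediate
21 | tetradecanoyl chloride | CCCCCCCCCCCCCC(=O)Cl | starting material
22 | (1R,3S,6S)-1,5,5-trimethyl-6-[(1E)-3-oxobut-1-en-1-yl]-7-oxabicyclo[4.1.0]heptan-3-yl tetradecanoate | CCCCCCCCCCCCCC(=O)O[C@H]1CC(C)(C)[C@]2(/C=C/C(C)=O)O[C@]2(C)C1 | target

Total step count: 11
Longest linear sequence: 11 steps (1 to 22)

Steps most likely to fail

Step 7. The base may enolise the ketone toward the silyloxy-bearing carbon so that silanolate is lost, or the aldolates may form but close too slowly at the temperature that the silyl ether tolerates. The fallback forms the same ring bond reductively without base and adds the oxirane afterwards. It sets out from 13: SmI2 in THF at −78 °C reduces the C–Cl bond to a samarium enolate that adds to the ketone (intramolecular Reformatsky reaction) and should give ethyl (4S)-4-(tert-butyldimethylsilyloxy)-2-hydroxy-2,6,6-trimethylcyclohexane-1-carboxylate F1. Dehydration with SOCl2 and pyridine, followed by DBU to bring the double bond into conjugation, gives ethyl (4R)-4-(tert-butyldimethylsilyloxy)-2,6,6-trimethylcyclohex-1-ene-1-carboxylate F2. Reduction with iBu2AlH gives [(4R)-4-(tert-butyldimethylsilyloxy)-2,6,6-trimethylcyclohex-1-en-1-yl]methanol F3. Sharpless epoxidation of this allylic alcohol (Ti(OiPr)4, D-(−)-diethyl tartrate, tBuOOH, CH2Cl2, −20 °C), which should deliver oxygen to the face anti to the silyloxy group, comes back to the route at 16.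

Step 5. Proton transfer from the chlorinated ester to unreacted enolate may give over-chlorination and returned starting ester. The fallback sets out from 9 and replaces the basic enolate by a neutral nucleophile: the enolate is trapped with Me3SiCl and isolated by non-aqueous work-up as the ketene silyl acetal (5R)-5-(tert-butyldimethylsilyloxy)-1-ethoxy-3,3,7-trimethyl-1-(trimethylsilyloxy)octa-1,7-diene F4, which is chlorinated with N-chlorosuccinimide in CH2Cl2 at 0 °C and comes back to the route at 11.

Step 9. Attack of the stabilised phosphonate anion on a carbonyl carbon flanked by two fully substituted carbons may be too slow, so that the aldehyde is returned or degrades. The fallback sets out from 18 and builds the enone by aldol addition and elimination: the small lithium enolate of acetone (LiN(iPr)2, acetone, THF, −78 °C) should add to give 4-hydroxy-4-[(1R,4S,6R)-4-(tert-butyldimethylsilyloxy)-2,2,6-trimethyl-7-oxabicyclo[4.1.0]heptan-1-yl]butan-2-one F5 as a mixture of carbinol epimers, and mesylation (MsCl, Et3N) followed by DBU eliminates by the E1cB path and comes back to the route at 19.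

Further compounds
F1 | step 7 | ethyl (4S)-4-(tert-butyldimethylsilyloxy)-2-hydroxy-2,6,6-trimethylcyclohexane-1-carboxylate | CC(C)(C)[Si](C)(C)O[C@H]1CC(C)(C)C(C(=O)OCC)C(C)(O)C1
F2 | step 7 | ethyl (4R)-4-(tert-butyldimethylsilyloxy)-2,6,6-trimethylcyclohex-1-ene-1-carboxylate | CC(C)(C)[Si](C)(C)O[C@H]1CC(C)(C)C(C(=O)OCC)=C(C)C1
F3 | step 7 | [(4R)-4-(tert-butyldimethylsilyloxy)-2,6,6-trimethylcyclohex-1-en-1-yl]methanol | CC(C)(C)[Si](C)(C)O[C@H]1CC(C)(C)C(CO)=C(C)C1
F4 | step 5 | (5R)-5-(tert-butyldimethylsilyloxy)-1-ethoxy-3,3,7-trimethyl-1-(trimethylsilyloxy)octa-1,7-diene | CCOC(O[Si](C)(C)C)=CC(C)(C)C[C@H](O[Si](C)(C)C(C)(C)C)CC(C)=C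
F5 | step 9 | 4-hydroxy-4-[(1R,4S,6R)-4-(tert-butyldimethylsilyloxy)-2,2,6-trimethyl-7-oxabicyclo[4.1.0]heptan-1-yl]butan-2-one | CC(C)(C)[Si](C)(C)O[C@H]1CC(C)(C)[C@]2(C(O)CC(C)=O)O[C@]2(C)C1
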